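Violet and grey are neighbours: violet differs from grey in its charge of free monomer, 15 mM against 8.0 mM, at the same initiator charge, and the average length divides monomer in chains by chains begun.

| setting | violet | grey |
|---|---|---|
| free monomer | 15 mM | 8.0 mM |
| initiator | 0.32 mM | 0.32 mM |
| time | 15 min | 15 min |

    free monomer + living end → monomer in chains + living end, rate k1*[living end]*[free monomer] (k1 = 92.0 M⁻¹ s⁻¹)
    2 initiator → spent initiator A (k2 = 109 M⁻¹ s⁻¹)
    free monomer + initiator → living end + monomer in chains (k3 = 0.113 M⁻¹ s⁻¹)
    initiator → spent initiator B (k4 = 0.0105 s⁻¹)

- a step written with two of one species runs at k times the square of its concentration and takes two of it each time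
- the average divides the monomer in chains by the number of chains begun, living and dead together
- run time (violet): 15 min

- which of the two ends with the longer chains by the average number of monomer units in a chain (chains begun, living or dead) ("neither" if they lie within 10 %) (violet / grey / neither)
- average number of monomer units in a chain (chains begun, living or dead) at the end, violet
- average number of monomer units in a chain (chains begun, living or dead) at the end, grey

Follow one initiator molecule in violet. Free monomer captures it at 0.00169 s⁻¹, it decays alone at 0.0105 s⁻¹, or it pairs with another initiator at 0.0698 s⁻¹ at the charge, a rate that falls in step with c(initiator). Summing its chance of capture as c(initiator) runs down gives 4.63 %: the capture yield, (capture/pairing)·ln(1 + pairing/(capture + decay)), the share of charged initiator that begins a chain. Free monomer is held at its charge here because the initiator's half-life by lone decay, 1.1 min, is shorter than the 8.48 min free monomer then needs to halve.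

So violet gets c(living end) = 0.0148 mM. Grey, with capture at 9.04 × 10⁻⁴ s⁻¹, has a yield of 2.54 % and 0.00814 mM. No step removes a living end, so free monomer falls pseudo-first-order. That gives a length of 716 in violet, longer than the 482 in grey.

The forecast names violet, with 710 (650 to 770) for violet and 465 (425 to 510) for grey, holding that “only about 4–5% of it starts chains”.

The simulation puts the longer chains in violet, with 708 in violet and 466 in grey, and with living ends at 0.0143 mM and 0.00796 mM at 15.0 min.

In grey at 6.84 min, the half-life of initiator by lone decay is 1.1 min, shorter than the 17 min by capture. By 7.50 min, 0.0874 % of the initiator charge stands in grey beside 74.6 % of its free monomer. Carried to the neighbour of grey charged with 1.3 mM of initiator, the capture yield is 1.04 %, which gives 0.0135 mM of living ends and a length of 399. That neighbour holds 0.0131 mM and reaches 395, so 4.06 times grey's initiator charge gave 1.65 times its living ends.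

(The numbers were set for the occasion; what happens was integrated by code.)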